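**Strategy.** Each pyranone ring (O1–C2–C3–C4, fused through C4a/C8a to phloroglucinol ring A) is a β-lactone O–C2–C3–C(=O) with the two ring-A carbons inserted into its acyl–oxygen bond. The C3–C3'' bond, which joins two carbons of like polarity, is therefore made first, by oxidative cross-coupling of two quasi-enantiomeric β-lactone enolates that cannot ring-open by E1cB; this fixes all four stereocentres. In the key step 3,5-bis(benzyloxy)benzyne inserts into both lactone acyl–O bonds: the anisyl-bearing four-membered ring (and its twin) grows by two atoms into the chroman-4-one, regiocontrolled by the aryne's 3-alkoxy group, with retention at C2. Hydrogenolysis then frees the five phenols.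

Key step: step 10

Assumption (chemistry): the 2,3-trans arrangement is taken as the thermodynamically preferred one at each enolisable C3, so only C2 and C2'' must be fixed absolutely; β-keto ester 5 and phenol 10 are taken as purchasable.

Step 1
Reactants: 1 ethyl 3-(4-methoxyphenyl)-3-oxopropanoate
Product: 2 ethyl (S)-3-hydroxy-3-(4-methoxyphenyl)propanoate
Conditions: RuCl(p-cymene)[(S,S)-TsDPEN] (1 mol %), HCO2H/Et3N (5:2), 30 °C
Reagents that add atoms: none
Why: Noyori–Ikariya asymmetric transfer hydrogenation of an aryl ketone, in which the (S,S)-diamine ruthenium hydride should deliver hydrogen to the face fixed by the aryl CH–π contact, as with acetophenones, and so set the (S)-carbinol that becomes C2.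

Step 2
Reactants: 2 ethyl (S)-3-hydroxy-3-(4-methoxyphenyl)propanoate
Product: 3 (S)-3-hydroxy-3-(4-methoxyphenyl)propanoic acid
Conditions: LiOH·H2O, THF/H2O, 0 °C; then 1 M HCl to pH 3 at 0 °C
Reagents that add atoms: lithium hydroxide, [Li+].[OH-]
Why: Ester saponification at 0 °C does not touch the carbinol centre, and cold, mild acidification should avoid ionisation of the 4-methoxybenzylic alcohol.

Step 3
Reactants: 3 (S)-3-hydroxy-3-(4-methoxyphenyl)propanoic acid
Product: 4 (S)-4-(4-methoxyphenyl)oxetan-2-one
Conditions: PhSO2Cl, pyridine, 0 °C, then 4 °C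
Reagents that add atoms: none
Why: β-Lactonisation by carboxyl activation: the mixed carboxylic–sulfonic anhydride is attacked by the β-hydroxyl (4-exo-trig), so the carbinol C–O bond is not broken and the centre stays (S); the product is kept cold because 4-aryl β-lactones with donor aryl groups lose CO2 on warming.

Step 4
Reactants: 5 ethyl 3-[4-(benzyloxy)phenyl]-3-oxopropanoate
Product: 6 ethyl (R)-3-[4-(benzyloxy)phenyl]-3-hydroxypropanoate
Conditions: RuCl(p-cymene)[(R,R)-TsDPEN] (1 mol %), HCO2H/Et3N (5:2), 30 °C
Reagents that add atoms: none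
Why: The same Noyori–Ikariya transfer hydrogenation with the enantiomeric catalyst should give the (R)-carbinol that becomes C2''.

Step 5
Reactants: 6 ethyl (R)-3-[4-(benzyloxy)phenyl]-3-hydroxypropanoate
Product: 7 (R)-3-[4-(benzyloxy)phenyl]-3-hydroxypropanoic acid
Conditions: LiOH·H2O, THF/H2O, 0 °C; then 1 M HCl to pH 3 at 0 °C
Reagents that add atoms: lithium hydroxide, [Li+].[OH-]
Why: Ester saponification as in step 2, with the carbinol centre untouched.

Step 6
Reactants: 7 (R)-3-[4-(benzyloxy)phenyl]-3-hydroxypropanoic acid
Product: 8 (R)-4-[4-(benzyloxy)phenyl]oxetan-2-one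
Conditions: PhSO2Cl, pyridine, 0 °C, then 4 °C
Reagents that add atoms: none
Why: β-Lactonisation by carboxyl activation as in step 3, with retention at the carbinol carbon.

Step 7
Reactants: 4 (S)-4-(4-methoxyphenyl)oxetan-2-one (3 equiv); 8 (R)-4-[4-(benzyloxy)phenyl]oxetan-2-one (1 equiv)
Product: 9 (3R,4S)-3-{(3S,4R)-4-[4-(benzyloxy)phenyl]-2-oxooxetan-3-yl}-4-(4-methoxyphenyl)oxetan-2-one (trans,trans bis-β-lactone)
Conditions: LiN(iPr)2, THF, −78 °C; then Cu(O2CCH(Et)Bu)2, −78 → −45 °C; cold NH4Cl quench
Reagents that add atoms: none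
Why: Oxidative coupling of ester-type enolates by a divalent copper carboxylate: the planar four-membered ring holds the enolate π-system orthogonal to the C4–O bond, so ring opening by E1cB is blocked, and each C3 should bond on the face anti to its C4 aryl group to give the trans,trans dimer; the cross product is favoured only statistically by the excess of 4 and should be separable from the two twofold-symmetric homodimers.

Step 8
Reactants: 10 3,5-bis(benzyloxy)phenol
Product: 11 2-bromo-3,5-bis(benzyloxy)phenol
Conditions: NBS (1.0 equiv), i-Pr2NH (10 mol %), CH2Cl2, −78 → 0 °C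
Reagents that add atoms: N-bromosuccinimide, O=C1CCC(=O)N1Br
Why: Amine-mediated ortho-selective electrophilic bromination of a phenol, in which the N-bromoamine is delivered by hydrogen bonding to the position next to the free OH (also para to one benzyloxy group) and not to the hindered position between the two ethers.

Step 9
Reactants: 11 2-bromo-3,5-bis(benzyloxy)phenol
Product: 14 3,5-bis(benzyloxy)-2-(trimethylsilyl)phenyl trifluoromethanesulfonate, via aryl trimethylsilyl ether 12 (not isolated), via lithium 2-silylphenoxide 13 (not isolated)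
Conditions: (Me3Si)2NH, THF, 65 °C, evaporate; n-BuLi, THF, −100 °C; then Tf2O, −100 → −78 °C
Reagents that add atoms: hexamethyldisilazane, C[Si](C)(C)N[Si](C)(C)C; trifluoromethanesulfonic anhydride, O=S(=O)(OS(=O)(=O)C(F)(F)F)C(F)(F)F
Why: Standard entry to an o-silylaryl triflate aryne precursor: O-silylation, bromine–lithium exchange followed by 1,3-O-to-C silyl shift (retro-Brook rearrangement), and O-triflation of the resulting lithium phenoxide.

Step 10
Reactants: 9 trans,trans bis-β-lactone; 14 3,5-bis(benzyloxy)-2-(trimethylsilyl)phenyl trifluoromethanesulfonate (3 equiv)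
Product: 17 (2S,3R)-5,7-bis(benzyloxy)-3-{(2R,3S)-5,7-bis(benzyloxy)-2-[4-(benzyloxy)phenyl]-4-oxochroman-3-yl}-2-(4-methoxyphenyl)chroman-4-one, via 3,5-bis(benzyloxy)benzyne 15 (not isolated), via mono-expanded lactone 16 (not isolated)
Conditions: CsF (6 equiv), 18-crown-6, MeCN/toluene (1:1), 0 → 23 °C, slow addition of 14
Reagents that add atoms: none
Why: Proposed new method: fluoride turns 14 into aryne 15, whose C1 (remote from the C3 benzyloxy group) is attacked by the ring oxygen of the strained lactone, and the aryl carbanion thus placed at C2 takes over the adjacent acyl group through a four-membered transition state, so that the two aryne carbons become C8a and C4a inside the O1–C4 bond; a fluoride-relayed course (the o-fluoroaryl anion opens the lactone at the acyl carbon, then the benzylic cesium alkoxide displaces fluoride by SNAr ortho to the new ketone) leads to the same product. The closest known reaction types are the insertion of arynes into the N–C(=O) bond of β-lactams, which gives 2,3-dihydroquinolin-4-ones, and into the C–O bond of carboxylic acids, which gives o-hydroxyaryl ketones. Both pyranone rings are closed in this way, as two-atom ring expansions of the four-membered lactones (the benzyloxyphenyl half first in the drawing of 16, then the anisyl half), not by cyclisation of an open chain. No stereocentre is created: C2, C3, C2'' and C3'' are carried over from 9 with retention because the C2–O1 and C3–C4 bonds stay intact, and the 2,3-trans arrangement is also the stable one at the enolisable C3 centres. The step needs O1 at C8a and the acyl group at C4a next to the 5-benzyloxy group, which the 3-alkoxy substituent of the aryne should secure by polarising the triple bond, and it needs acyl–oxygen instead of alkyl–oxygen cleavage, which the hard aryl anion and the acyloxonium character of the adduct should secure; anhydrous, nearly neutral conditions at or below 23 °C should spare the first-formed flavanone.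

Step 11
Reactants: 17 pentabenzyl ether of the target
Product: 18 (2S,3R)-5,7-dihydroxy-3-[(2R,3S)-5,7-dihydroxy-2-(4-hydroxyphenyl)-4-oxochroman-3-yl]-2-(4-methoxyphenyl)chroman-4-one (target)
Conditions: H2 (1 atm), Pd/C, EtOAc/THF, 23 °C
Reagents that add atoms: none
Why: Catalytic hydrogenolysis of the five benzyl aryl ethers under neutral conditions, stopped at full debenzylation; the methyl ether, the ketones and the ring C2–O1 bonds react more slowly, and no base is present that could open the flavanone rings or epimerise C2/C3.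

**Compound list**

1 | ethyl 3-(4-methoxyphenyl)-3-oxopropanoate | CCOC(=O)CC(=O)c1ccc(OC)cc1 | starting material
2 | ethyl (S)-3-hydroxy-3-(4-methoxyphenyl)propanoate | CCOC(=O)C[C@H](O)c1ccc(OC)cc1 | intermediate
3 | (S)-3-hydroxy-3-(4-methoxyphenyl)propanoic acid | OC(=O)C[C@H](O)c1ccc(OC)cc1 | intermediate
4 | (S)-4-(4-methoxyphenyl)oxetan-2-one | COc1ccc([C@H]2OC(=O)C2)cc1 | intermediate
5 | ethyl 3-[4-(benzyloxy)phenyl]-3-oxopropanoate | CCOC(=O)CC(=O)c1ccc(OCc2ccccc2)cc1 | starting material
6 | ethyl (R)-3-[4-(benzyloxy)phenyl]-3-hydroxypropanoate | CCOC(=O)C[C@@H](O)c1ccc(OCc2ccccc2)cc1 | intermediate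
7 | (R)-3-[4-(benzyloxy)phenyl]-3-hydroxypropanoic acid | OC(=O)C[C@@H](O)c1ccc(OCc2ccccc2)cc1 | intermediate
8 | (R)-4-[4-(benzyloxy)phenyl]oxetan-2-one | O=C1C[C@H](c2ccc(OCc3ccccc3)cc2)O1 | intermediate
9 | (3R,4S)-3-{(3S,4R)-4-[4-(benzyloxy)phenyl]-2-oxooxetan-3-yl}-4-(4-methoxyphenyl)oxetan-2-one | COc1ccc([C@H]2OC(=O)[C@@H]2[C@@H]2C(=O)O[C@H]2c2ccc(OCc3ccccc3)cc2)cc1 | intermediate
10 | 3,5-bis(benzyloxy)phenol | Oc1cc(OCc2ccccc2)cc(OCc2ccccc2)c1 | starting material
11 | 2-bromo-3,5-bis(benzyloxy)phenol | Oc1cc(OCc2ccccc2)cc(OCc2ccccc2)c1Br | intermediate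
12 | [2-bromo-3,5-bis(benzyloxy)phenoxy]trimethylsilane | C[Si](C)(C)Oc1cc(OCc2ccccc2)cc(OCc2ccccc2)c1Br | intermediate (not isolated)
13 | lithium 3,5-bis(benzyloxy)-2-(trimethylsilyl)phenoxide | [Li+].[O-]c1cc(OCc2ccccc2)cc(OCc2ccccc2)c1[Si](C)(C)C | intermediate (not isolated)
14 | 3,5-bis(benzyloxy)-2-(trimethylsilyl)phenyl trifluoromethanesulfonate | C[Si](C)(C)c1c(OCc2ccccc2)cc(OCc2ccccc2)cc1OS(=O)(=O)C(F)(F)F | intermediate
15 | 3,5-bis(benzyloxy)benzyne (1,2-didehydro-3,5-bis(benzyloxy)benzene) | C1#CC(OCc2ccccc2)=CC(OCc2ccccc2)=C1 | intermediate (not isolated)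
16 | (3R,4S)-3-{(2R,3S)-5,7-bis(benzyloxy)-2-[4-(benzyloxy)phenyl]-4-oxochroman-3-yl}-4-(4-methoxyphenyl)oxetan-2-one | COc1ccc([C@H]2OC(=O)[C@@H]2[C@@H]2C(=O)c3c(OCc4ccccc4)cc(OCc4ccccc4)cc3O[C@H]2c2ccc(OCc3ccccc3)cc2)cc1 | intermediate (not isolated)
17 | (2S,3R)-5,7-bis(benzyloxy)-3-{(2R,3S)-5,7-bis(benzyloxy)-2-[4-(benzyloxy)phenyl]-4-oxochroman-3-yl}-2-(4-methoxyphenyl)chroman-4-one | COc1ccc([C@H]2Oc3cc(OCc4ccccc4)cc(OCc4ccccc4)c3C(=O)[C@@H]2[C@@H]2C(=O)c3c(OCc4ccccc4)cc(OCc4ccccc4)cc3O[C@H]2c2ccc(OCc3ccccc3)cc2)cc1 | intermediate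
18 | (2S,3R)-5,7-dihydroxy-3-[(2R,3S)-5,7-dihydroxy-2-(4-hydroxyphenyl)-4-oxochroman-3-yl]-2-(4-methoxyphenyl)chroman-4-one | COc1ccc([C@H]2Oc3cc(O)cc(O)c3C(=O)[C@@H]2[C@@H]2C(=O)c3c(O)cc(O)cc3O[C@H]2c2ccc(O)cc2)cc1 | target

**Step count and risks**

Total steps: 11. Longest linear sequence: 6 steps (1, 2, 3, 7, 10, 11).

Steps most likely to fail:

Step 10 (proposed new method). The weakly basic lactone oxygen may fail to capture the aryne before fluoride or solvent consumes it. Insertion may also run through carbonyl-oxygen attack with cleavage of the benzylic C2–O bond and loss of configuration at C2, and the first-formed flavanone may ring-open under the fluoride base. The fallback sets out from 9 and comes back at 17, using only known steps. 1-Fluoro-3,5-bis(benzyloxy)benzene F1 (from 1,3,5-trifluorobenzene and NaOCH2Ph) is brominated with NBS next to fluorine to give 2-bromo-1-fluoro-3,5-bis(benzyloxy)benzene F2. Bromine–lithium exchange (n-BuLi, THF, −78 °C) gives the o-fluoroaryllithium, which should add to both lactone carbonyls of 9 with acyl–oxygen cleavage to give the bis(β-hydroxy o-fluoroaryl ketone) F3. Cs2CO3 in DMF should then close both rings by intramolecular SNAr at C–F, with neither C2–O bond touched, to reach 17.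

Step 7. The two near-identical enolates pair only statistically, and the lactone enolates may fragment thermally before oxidation. The fallback sets out from 8 and comes back at 16. Lactone 8 is first expanded on its own to (R)-5,7-bis(benzyloxy)-2-[4-(benzyloxy)phenyl]chroman-4-one F4 (by the aryllithium/SNAr sequence above, or by the aryne expansion). The lithium enolates of ketone F4 and lactone 4 (LiN(iPr)2, THF, −78 °C) are then cross-coupled with Fe(acac)3; the two different enolate classes should favour the hetero-product, each bond again forming anti to the neighbouring aryl group. This gives 16 as an isolated compound, which needs a single aryne insertion to reach 17.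

Step 11. Over-reduction may occur: hydrogenolytic opening of the benzylic C2–O1 bonds or reduction of the aryl ketones once the phenols are free. The fallback sets out from 17 and comes back at 18: BCl3 with pentamethylbenzene as cation scavenger in CH2Cl2 at −78 °C should cleave the benzyl ethers while the aryl methyl ether survives. This fallback makes no new compound (F0).

Further compounds
F1 | step 10 | 1-fluoro-3,5-bis(benzyloxy)benzene | Fc1cc(OCc2ccccc2)cc(OCc2ccccc2)c1
F2 | step 10 | 2-bromo-1-fluoro-3,5-bis(benzyloxy)benzene | Fc1cc(OCc2ccccc2)cc(OCc2ccccc2)c1Br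
F3 | step 10 | bis(β-hydroxy o-fluoroaryl ketone) from double acyl–oxygen opening of 9: 1,4-bis[2-fluoro-4,6-bis(benzyloxy)phenyl]butane-1,4-dione bearing hydroxy(4-methoxyphenyl)methyl at C2 and [4-(benzyloxy)phenyl](hydroxy)methyl at C3, all four stereocentres as in 9 | COc1ccc([C@@H](O)[C@H](C(=O)c2c(F)cc(OCc3ccccc3)cc2OCc2ccccc2)[C@H](C(=O)c2c(F)cc(OCc3ccccc3)cc2OCc2ccccc2)[C@@H](O)c2ccc(OCc3ccccc3)cc2)cc1
F4 | step 7 | (R)-5,7-bis(benzyloxy)-2-[4-(benzyloxy)phenyl]chroman-4-one | O=C1C[C@H](c2ccc(OCc3ccccc3)cc2)Oc2cc(OCc3ccccc3)cc(OCc3ccccc3)c21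
F0 | step 11 | none | none
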